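**The decision.** 3 questions come down to one decision: which recipe do you charge for the next flask of 20 min, winter or dawn?

| setting | north-east | south-east | winter | dawn |
|---|---|---|---|---|
| starting material | 0.068 M | 0.068 M | 0.068 M | 0.068 M |
| reagent | 0.35 equiv | 1.6 equiv | 1.80 equiv | 0.600 equiv |
| protic impurity | 6.8 mM | 6.8 mM | 6.80 mM | 6.80 mM |
| free catalyst | 11 mol% | 11 mol% | 11 mol% | 11 mol% |
| remark | run made earlier | run made earlier |  |  |
| time |  |  | 20 min | 20 min |

1. which of the two ends with the higher amount of product, in percent of the starting material charged ("neither" if they lie within 2 percentage points) (winter / dawn / neither)
2. product at the end, in percent of the starting material charged, winter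
3. product at the end, in percent of the starting material charged, dawn

- north-east (time / min: product / %, starting material / %): 2.00: 17, 73; 5.00: 22, 67; 10.0: 24, 67; 15.0: 24, 67; 20.0: 22, 65
- south-east (time / min: product / %, starting material / %): 4.00: 62, 25; 8.00: 69, 21; 12.0: 70, 20; 15.0: 69, 21; 20.0: 70, 21

(standard deviation of a reading: 1.5 percentage points)

- the numbers in the tables scatter with a standard deviation of 1.5 percentage points

**The stops.** The earlier runs stop moving by their second reading, at 5.00 min in north-east and 8.00 min in south-east, so you want the level where a flask stops, not its speed. South-east then averages 69.5 % product and 20.8 % starting material. Their sum is close to the 90.0 % that remains if protic impurity takes its own amount of starting material.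

**The quotient.** Counting one reagent per product, you reckon that south-east keeps 90.5 % of reagent, in percent of the starting material charged. Read from these averages, with their scatter, that gives 54.4 /M for c(product) divided by c(starting material) times c(reagent) at the stop, the stall quotient, or apparent equilibrium constant. The same count leaves north-east 12.0 %, less than south-east, so the scatter weighs more on its quotient of 42.4 /M. I carry the south-east value.

**My reckoning.** Let x be product as a fraction of the starting material charged, a the available share and b the equivalents of reagent. I take the stop to be a balance of forward and back rates, which puts it at x = quotient · c(starting material) · (a − x)(b − x), and you take the smaller root. Winter gives 72.0 % and dawn 39.2 %, so you charge winter.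

**The forecast.** It also names winter, with 72 % (68 % to 76 %) for winter and 37 % (32 % to 42 %) for dawn, noting “Both runs stall with both partners remaining”. My dawn figure lies above its value, inside its range.

**The flask.** Winter ends at 72.6 % and dawn at 39.2 %.

    starting material + reagent + free catalyst ⇌ product + free catalyst, rate k1*[starting material]*[reagent]*[free catalyst] forward; the back reaction follows from the equilibrium constant (K = 61.0 /M, k = 15.0 /M²/s)
    starting material + protic impurity → quenched substrate (k = 1.70 /M/s)
    reagent + free catalyst → spent catalyst (k = 0.0140 /M/s)

**The comparison.** In winter, the product step has half of its turnover up to 20 min behind it by 0.751 min, while the reagent half-life by the path to spent catalyst is 120 min at 0.751 min, much longer. At 20 min, winter stands at a stall quotient of 61.4 /M, and for winter's neighbour with 0.17 M of starting material and 0.0400 equiv of protic impurity, the root with 54.4 /M gives 86.1 %, and that flask ends at 86.1 %.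

The readings stem from a simulated flask with constants of no real substance.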